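**Strategy.** Ring atoms are called C1 (CMe2), C2 (CHBr), C3 (alkylidene carbon), C4 (CHCl), C5 and C6 (CHCl); the side chain is C8(H)= and C9H2Br. Everything rests on the C1–C2 disconnection. The key step exploits the C6 chloride beside the gem-dimethyl carbon C1: an acyclic, enantiopure chlorohydrin triflate ionises with a 1,2-chlorine shift, and the resulting β-chloro tertiary cation alkylates a tethered furan. This closes the cyclohexane, forms quaternary C1 and sets C6–Cl in one operation. The furan is the latent (Z)-C2–C3(=C8)–C9 unit: photooxygenation, hydroxyl-directed reduction, lactone reduction and three stereospecific halide displacements complete the target.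

Key step: step 6

Remark: the facial sense of the (R)-phosphoric acid (step 1) and of the D-fructose-derived ketone (step 4) is taken from the parent aryl aldehyde and trisubstituted alkene cases; the antipodal catalysts would be used if the sense were opposite.

Step 1
Reactants: 1 furan-3-carbaldehyde; 2 allylboronic acid pinacol ester
Product: 4 (1R)-1-(furan-3-yl)but-3-en-1-ol, via borate ester 3 (not isolated)
Conditions: (R)-TRIP (5 mol %), toluene, −30 °C; aq. NaHCO3 work-up
Reagents that add atoms: allylboronic acid pinacol ester, C=CCB1OC(C)(C)C(C)(C)O1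
Why: Chiral phosphoric acid-catalysed allylboration through a closed chair transition state; the (R)-acid is chosen to deliver the allyl group to the Re face, which sets the carbinol centre (later ring C4) as R.

Step 2
Reactants: 4 (1R)-1-(furan-3-yl)but-3-en-1-ol
Product: 5 tert-butyl{[(1R)-1-(furan-3-yl)but-3-en-1-yl]oxy}diphenylsilane
Conditions: TBDPSCl, imidazole, DMF, rt
Reagents that add atoms: tert-butyl(chloro)diphenylsilane, CC(C)(C)[Si](Cl)(c1ccccc1)c1ccccc1
Why: Standard imidazole-promoted silylation; the bulky, weakly basic silyl ether is chosen so that the furylic oxygen should neither ionise nor capture the cation in step 6.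

Step 3
Reactants: 5 the silyl ether of step 2; 6 2-methylbut-2-ene
Product: 7 tert-butyl{[(1R)-1-(furan-3-yl)-4-methylpent-3-en-1-yl]oxy}diphenylsilane
Conditions: Grubbs II (5 mol %), 2-methylbut-2-ene (excess), CH2Cl2, 40 °C
Reagents that add atoms: 2-methylbut-2-ene, CC=C(C)C
Why: Olefin cross-metathesis with excess 2-methylbut-2-ene should convert the terminal alkene into the prenyl alkene; the furan and the silyl ether are inert to the ruthenium carbene.

Step 4
Reactants: 7 the prenyl compound of step 3
Product: 8 tert-butyl{(1R)-2-[(2R)-3,3-dimethyloxiran-2-yl]-1-(furan-3-yl)ethoxy}diphenylsilane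
Conditions: D-fructose-derived Shi ketone (30 mol %), Oxone, K2CO3, Bu4NHSO4, MeCN/DMM/aq. borate buffer, 0 °C
Reagents that add atoms: potassium peroxymonosulfate (Oxone), [K+].[O-]S(=O)(=O)OO
Why: Shi asymmetric epoxidation (dioxirane, spiro transition state); the electron-rich trisubstituted alkene should react faster than the furan, and the D-fructose-derived ketone is chosen to give the (R)-epoxide, whose C–O centre later becomes C6.

Step 5
Reactants: 8 the epoxide of step 4
Product: 9 (3R,5R)-5-[(tert-butyldiphenylsilyl)oxy]-2-chloro-5-(furan-3-yl)-2-methylpentan-3-ol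
Conditions: HCl (1 M in Et2O, 1.2 equiv), CH2Cl2, −60 → −30 °C
Reagents that add atoms: hydrogen chloride, Cl
Why: Acid-assisted Markovnikov opening of the trisubstituted epoxide by chloride at the tertiary carbon leaves the secondary C–O stereocentre untouched; the regiochemistry is not critical, because either chlorohydrin regioisomer would ionise to the same chloronium ion in step 6.

Step 6
Reactants: 9 the chlorohydrin of step 5
Product: 11 (4R,6S)-4-[(tert-butyldiphenylsilyl)oxy]-6-chloro-7,7-dimethyl-4,5,6,7-tetrahydro-1-benzofuran, via secondary triflate 10 (not isolated)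
Conditions: Tf2O, 2,6-di-tert-butyl-4-methylpyridine, CH2Cl2, −78 °C; then (CF3)2CHOH, −40 → 0 °C
Reagents that add atoms: none
Why: Proposed new method: triflation of the secondary carbinol (ring C6) gives 10, whose C–OTf bond is displaced from the rear by the neighbouring tertiary chlorine (1,2-shift through a chloronium ion that opens to the β-chloro tertiary cation at C1), and the furan α-carbon (ring C2) captures this cation before loss of a proton restores the furan; the closest known reaction types are the solvolytic generation of configurationally stable chloronium ions from enantioenriched β-chloro sulfonates, halonium-initiated cation–π cyclisations and furan-terminated cationic cyclisations of epoxides. The cyclohexane closes in a 6-endo mode with respect to the furan C2=C3 bond, an intramolecular Friedel–Crafts alkylation at the α-carbon, which is far more nucleophilic than the β-carbon that the tether could also reach. The only new stereocentre, C6–Cl, is controlled by the carbinol centre set in step 4: the anti-periplanar chlorine shift inverts it, and chloronium ions should not racemise by olefin-to-olefin transfer. The step needs chemoselectivity between ionisation of the secondary triflate and of the furylic C4–O bond, and between C- and O-capture of the cation. No Lewis or Brønsted acid is present (hindered pyridine buffer), and the bulky silyl ether is both a poor leaving group and a poor nucleophile.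

Step 7
Reactants: 11 the tetrahydrobenzofuran of step 6
Product: 12 (4R,6S)-6-chloro-7,7-dimethyl-4,5,6,7-tetrahydro-1-benzofuran-4-ol
Conditions: TBAF, THF, 0 °C → rt
Reagents that add atoms: none
Why: Fluoride-mediated desilylation; the secondary neopentylic chloride (equatorial, no anti-periplanar hydrogen) and the furan should survive fluoride at this temperature.

Step 8
Reactants: 12 the furyl alcohol of step 7
Product: 14 (4R,6S)-6-chloro-4,7a-dihydroxy-7,7-dimethyl-5,6,7,7a-tetrahydro-1-benzofuran-2(4H)-one (7a-epimers), via furan endoperoxide 13 (not isolated)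
Conditions: O2, tetraphenylporphyrin (cat.), hν (visible), i-Pr2NEt, CH2Cl2, −78 °C → rt; aq. citric acid work-up
Reagents that add atoms: dioxygen, O=O
Why: Singlet-oxygen [4+2] cycloaddition across the furan α-carbons followed by base-induced Kornblum–DeLaMare fragmentation of 13; only C9 carries a hydrogen, so the carbonyl must end at C9 and the hemiketal at C2.

Step 9
Reactants: 14 the hydroxybutenolide of step 8
Product: 16 (4R,6S,7aS)-6-chloro-4-hydroxy-7,7-dimethyl-5,6,7,7a-tetrahydro-1-benzofuran-2(4H)-one, via hydroxy acid 15 (not isolated)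
Conditions: Me4NBH(OAc)3, MeCN/AcOH (1:1), −25 → 0 °C; then aq. HCl
Reagents that add atoms: none
Why: Evans–Saksena hydroxyl-directed reduction: 14 equilibrates with its open (Z)-γ-keto acid, the borohydride bound to the C4 oxygen delivers hydride to the C2 ketone on the face of that hydroxyl (1,3-anti diol, C2–O trans to C4–O and to C6–Cl), and the (Z)-γ-hydroxy acid 15 lactonises, which also differentiates C2–O and C9 from the free C4–OH.

Step 10
Reactants: 16 the hydroxy butenolide of step 9
Product: 17 (4S,6S,7aR)-4,6-dichloro-7,7-dimethyl-5,6,7,7a-tetrahydro-1-benzofuran-2(4H)-one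
Conditions: PPh3, N-chlorosuccinimide, THF, 0 °C → rt
Reagents that add atoms: N-chlorosuccinimide, O=C1CCC(=O)N1Cl
Why: Appel-type chlorination: SN2 displacement of the allylic oxyphosphonium with inversion should give the C4 chloride trans to C6–Cl; SN2′ attack at C8, the α-carbon of the unsaturated lactone, and ionisation are electronically disfavoured.

Step 11
Reactants: 17 the dichloro butenolide of step 10
Product: 19 (1R,3S,5S,6E)-3,5-dichloro-6-(2-hydroxyethylidene)-2,2-dimethylcyclohexan-1-ol (CH2OH cis to the carbinol carbon), via lactol 18 (not isolated)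
Conditions: DIBAL-H (4 equiv), CH2Cl2, −78 → −20 °C; Rochelle salt
Reagents that add atoms: none
Why: DIBAL-H 1,2-reduction of the butenolide through lactol 18 and its open hydroxy-enal form to the ene-1,4-diol; the C3=C8 geometry (C9 cis to C2) is fixed because C2–O and C9 were joined in the five-membered ring just opened.

Step 12
Reactants: 19 the ene-diol of step 11
Product: 20 (2S,3Z,4S,6S)-2-bromo-3-(2-bromoethylidene)-4,6-dichloro-1,1-dimethylcyclohexane
Conditions: CBr4, PPh3, CH2Cl2, −20 → 0 °C
Reagents that add atoms: carbon tetrabromide, BrC(Br)(Br)Br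
Why: Appel bromination of the primary allylic C9–OH and the secondary allylic C2–OH; SN2 inversion at C2 should place C2–Br cis to C6–Cl as in the target.

**Compound list**

1 | furan-3-carbaldehyde | O=Cc1ccoc1 | starting material
2 | allylboronic acid pinacol ester | C=CCB1OC(C)(C)C(C)(C)O1 | starting material
3 | 2-{[(1R)-1-(furan-3-yl)but-3-en-1-yl]oxy}-4,4,5,5-tetramethyl-1,3,2-dioxaborolane | CC1(C)OB(O[C@H](CC=C)c2ccoc2)OC1(C)C | intermediate (not isolated)
4 | (1R)-1-(furan-3-yl)but-3-en-1-ol | O[C@H](CC=C)c1ccoc1 | intermediate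
5 | tert-butyl{[(1R)-1-(furan-3-yl)but-3-en-1-yl]oxy}diphenylsilane | CC(C)(C)[Si](c1ccccc1)(c1ccccc1)O[C@H](CC=C)c1ccoc1 | intermediate
6 | 2-methylbut-2-ene | CC=C(C)C | starting material
7 | tert-butyl{[(1R)-1-(furan-3-yl)-4-methylpent-3-en-1-yl]oxy}diphenylsilane | CC(C)(C)[Si](c1ccccc1)(c1ccccc1)O[C@H](CC=C(C)C)c1ccoc1 | intermediate
8 | tert-butyl{(1R)-2-[(2R)-3,3-dimethyloxiran-2-yl]-1-(furan-3-yl)ethoxy}diphenylsilane | CC(C)(C)[Si](c1ccccc1)(c1ccccc1)O[C@H](C[C@H]1OC1(C)C)c1ccoc1 | intermediate
9 | (3R,5R)-5-[(tert-butyldiphenylsilyl)oxy]-2-chloro-5-(furan-3-yl)-2-methylpentan-3-ol | CC(C)(C)[Si](c1ccccc1)(c1ccccc1)O[C@H](C[C@@H](O)C(C)(C)Cl)c1ccoc1 | intermediate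
10 | (3R,5R)-5-[(tert-butyldiphenylsilyl)oxy]-2-chloro-5-(furan-3-yl)-2-methylpentan-3-yl trifluoromethanesulfonate | CC(C)(C)[Si](c1ccccc1)(c1ccccc1)O[C@H](C[C@@H](OS(=O)(=O)C(F)(F)F)C(C)(C)Cl)c1ccoc1 | intermediate (not isolated)
11 | (4R,6S)-4-[(tert-butyldiphenylsilyl)oxy]-6-chloro-7,7-dimethyl-4,5,6,7-tetrahydro-1-benzofuran (4-O cis to 6-Cl) | CC1(C)c2occc2[C@H](O[Si](C(C)(C)C)(c2ccccc2)c2ccccc2)C[C@@H]1Cl | intermediate
12 | (4R,6S)-6-chloro-7,7-dimethyl-4,5,6,7-tetrahydro-1-benzofuran-4-ol | CC1(C)c2occc2[C@H](O)C[C@@H]1Cl | intermediate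
13 | 2,7a-endoperoxide of 12 (2,3,7-trioxabicyclo[2.2.1]hept-5-ene fused to the chlorocyclohexanol; peroxide face not defined) | CC1(C)C23OOC(O2)C=C3[C@H](O)C[C@@H]1Cl | intermediate (not isolated)
14 | (4R,6S)-6-chloro-4,7a-dihydroxy-7,7-dimethyl-5,6,7,7a-tetrahydro-1-benzofuran-2(4H)-one (7a-epimers, ring tautomer of the keto acid) | CC1(C)C2(O)OC(=O)C=C2[C@H](O)C[C@@H]1Cl | intermediate
15 | (2Z)-2-[(2S,4S,6R)-4-chloro-2,6-dihydroxy-3,3-dimethylcyclohexylidene]acetic acid | CC1(C)[C@@H](O)/C(=C\C(=O)O)[C@H](O)C[C@@H]1Cl | intermediate (not isolated)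
16 | (4R,6S,7aS)-6-chloro-4-hydroxy-7,7-dimethyl-5,6,7,7a-tetrahydro-1-benzofuran-2(4H)-one | CC1(C)[C@H]2OC(=O)C=C2[C@H](O)C[C@@H]1Cl | intermediate
17 | (4S,6S,7aR)-4,6-dichloro-7,7-dimethyl-5,6,7,7a-tetrahydro-1-benzofuran-2(4H)-one | CC1(C)[C@H]2OC(=O)C=C2[C@@H](Cl)C[C@@H]1Cl | intermediate
18 | (4S,6S,7aR)-4,6-dichloro-7,7-dimethyl-2,4,5,6,7,7a-hexahydro-1-benzofuran-2-ol (anomers) | CC1(C)[C@H]2OC(O)C=C2[C@@H](Cl)C[C@@H]1Cl | intermediate (not isolated)
19 | (1R,3S,5S,6E)-3,5-dichloro-6-(2-hydroxyethylidene)-2,2-dimethylcyclohexan-1-ol (CH2OH cis to C1) | CC1(C)[C@@H](O)/C(=C\CO)[C@@H](Cl)C[C@@H]1Cl | intermediate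
20 | (2S,3Z,4S,6S)-2-bromo-3-(2-bromoethylidene)-4,6-dichloro-1,1-dimethylcyclohexane | CC1(C)[C@H](Br)/C(=C\CBr)[C@@H](Cl)C[C@@H]1Cl | target

**Totals.** Total step count: 12. Longest linear sequence: 12 steps (fully linear from furan-3-carbaldehyde).

**Steps most likely to fail**

1. Step 6 (labelled step). The tertiary cation may lose a proton (E1) faster than it cyclises, the silyl ether oxygen may capture the cation, or the furylic position may ionise. The fallback uses known chemistry and sets out from epoxide 8. A Lewis acid (MeAlCl2, CH2Cl2, −78 °C) should promote the furan-terminated epoxide cyclisation to (4R,6R)-4-[(tert-butyldiphenylsilyl)oxy]-7,7-dimethyl-4,5,6,7-tetrahydro-1-benzofuran-6-ol F1. The ring hydroxyl would then be replaced by chloride with inversion (PPh3, CCl4, reflux, or 1-chloro-N,N,2-trimethylpropenylamine). This comes back to the route at 11.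

2. Step 12. SN2 at the neopentylic allylic C2 is slow, so SN2′ attack at C8, ionisation with loss of configuration at C2, or cyclodehydration of the cis-ene-diol to a dihydrofuran may take over. The fallback sets out from lactone 17 and avoids the free diol. The allylic lactone C2–O bond is opened by bromide with inversion (TMSBr, cat. ZnBr2, CH2Cl2); the conjugated carbonyl suppresses both SN2′ and ionisation. This should give trimethylsilyl (2Z)-2-[(2S,4S,6S)-2-bromo-4,6-dichloro-3,3-dimethylcyclohexylidene]acetate F2. DIBAL-H at −78 °C would reduce the silyl ester to (2Z)-2-[(2S,4S,6S)-2-bromo-4,6-dichloro-3,3-dimethylcyclohexylidene]ethan-1-ol F3. CBr4/PPh3 on the primary alcohol then comes back to the route at 20.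

3. Step 9. Non-directed hydride delivery, or a poorly populated conformer for the internal delivery, would erode the facial selectivity at C2. The fallback sets out from 14 and replaces substrate direction by catalyst control. The open form is esterified (MeI, KHCO3, DMF) to methyl (2Z)-2-[(4S,6R)-4-chloro-6-hydroxy-3,3-dimethyl-2-oxocyclohexylidene]acetate F4. The ketone is reduced with a CBS oxazaborolidine and catecholborane, the catalyst enantiomer being chosen to add hydride syn to the C4 oxygen. This should give methyl (2Z)-2-[(2S,4S,6R)-4-chloro-2,6-dihydroxy-3,3-dimethylcyclohexylidene]acetate F5. Acid (CSA, CH2Cl2) lactonises F5, and the sequence comes back to the route at 16.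

**Further compounds**

F1 | step 6 | (4R,6R)-4-[(tert-butyldiphenylsilyl)oxy]-7,7-dimethyl-4,5,6,7-tetrahydro-1-benzofuran-6-ol | CC1(C)c2occc2[C@H](O[Si](C(C)(C)C)(c2ccccc2)c2ccccc2)C[C@H]1O
F2 | step 12 | trimethylsilyl (2Z)-2-[(2S,4S,6S)-2-bromo-4,6-dichloro-3,3-dimethylcyclohexylidene]acetate | CC1(C)[C@H](Br)/C(=C\C(=O)O[Si](C)(C)C)[C@@H](Cl)C[C@@H]1Cl
F3 | step 12 | (2Z)-2-[(2S,4S,6S)-2-bromo-4,6-dichloro-3,3-dimethylcyclohexylidene]ethan-1-ol | CC1(C)[C@H](Br)/C(=C\CO)[C@@H](Cl)C[C@@H]1Cl
F4 | step 9 | methyl (2Z)-2-[(4S,6R)-4-chloro-6-hydroxy-3,3-dimethyl-2-oxocyclohexylidene]acetate | CC1(C)C(=O)/C(=C\C(=O)OC)[C@H](O)C[C@@H]1Cl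
F5 | step 9 | methyl (2Z)-2-[(2S,4S,6R)-4-chloro-2,6-dihydroxy-3,3-dimethylcyclohexylidene]acetate | CC1(C)[C@@H](O)/C(=C\C(=O)OC)[C@H](O)C[C@@H]1Cl
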